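## Structural features

The target is a depside with no stereocentre: two benzene rings, A and B, joined only by an ester between the carbonyl carbon C7 on C1 of ring A and the oxygen on C4' of ring B. Ring A carries C1 acyl, C2 OCH3, C3 CH2OH, C4 OCH3, C5 H and C6 CH3. Ring B is a salicylic acid with C1' CO2H, C2' OH, C3' CH3, C4' O-acyl, C5' H and C6' CH3. Three groups are fragile: the C3 hydroxymethyl group, which lies between two methoxy groups and so ionises easily in acid and is prone to hydrogenolysis; the aryl ester, an acyl donor towards bases and nucleophiles; and the salicylic acid, which can lose CO2 under hot acidic conditions. The real difficulty is the ester bond: C7 is flanked by C2 OCH3 and C6 CH3, the phenol oxygen O4' has its own ortho methyl group, and O4' must be acylated while O2' stays free. The key step uses the triad C2'(OH)–C3'(CH3)–C4'(O-acyl) of ring B, which maps onto a ketene carbon followed by the two carbons of a 1-propynyl ester. C5', C6' and C1' come from an unsaturated diazo ketone, so O4' enters the ring already bearing the ring A acyl group.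

## Logic of the disconnections

22 is traced to 21 by cutting the O–Si bond on the C3 benzylic oxygen. A free hydroxyl there would capture ketenes and organolithium reagents earlier on. No skeletal simplification results, but every earlier step becomes compatible. The forward step must remove silicon without ionising the benzylic C–O bond or cleaving the aryl ester, so it is a buffered fluoride step placed last.

21 is traced to 20 by cutting the O–CH2Ph bond of the C1' carboxyl. The acid must be an ester while diazo and ketene chemistry is in play. The forward hydrogenolysis has to spare the benzylic silyl ether of ring A, and it is placed before desilylation because the free benzylic alcohol would be more exposed to reduction.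

20 is traced to 10 and 15 by cutting C2'–C3', C4'–C5' and C1'–C2' of ring B; the C5'–C6' bond also falls in this step because it arises by a 1,2-shift in 15. The cut removes ring B and the hindered esterification in one stroke and leaves two fragments of similar size in which O2' and O4' never need to be distinguished. The forward step needs the weakly polarised alkyne of 10 to add to a ketene in the correct orientation, 15 to carry the E alkene, and 10 not to act as an acyl donor.

10 is traced to 7 and 9 by cutting the O–C(sp) bond. The carboxylate oxygen is the nucleophile, so the crowding around C7 does not matter, and the fragment is reduced to a plain benzoic acid. The forward step must be non-acidic and cold because the product is an activated ester.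

9 is traced to 8 by cutting the C(sp)–I bond. The propynyl group has to be delivered as an electrophile, and a trivalent iodine leaving group does this; the gain is a commercial alkynylsilane. The forward step is an ipso-substitution of silicon by a trivalent iodine electrophile and must be run dry.

7 is traced through 5, 4 and 3 to 1 by cutting in turn C1–C7, C–Br, O–Si and the C3–CH2OH bond. The position between the two methoxy groups of 1 is the kinetically most acidic, so the one-carbon unit goes in by directed lithiation. The two remaining ring positions are then equivalent, so bromination has a single outcome. Halogen–lithium exchange and carboxylation then place C7.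

15 is traced to 13 by cutting the C=N2 bond, and 13 to 11 and 12 by cutting the C1'=C6' alkene. Diazo transfer onto a methyl ketone avoids bringing an acid chloride and a diazoalkane together next to a doubly activated alkene. The olefination must give the E alkene, with the ester trans to the acetyl group.

## Other disconnections considered

Alternative 1: Both bonds at the ester carbonyl carbon, C1–C7 and C7–O4', are cut. In the forward direction the ring A iodide 3-iodo-2,6-dimethoxy-4-methylbenzaldehyde A1, CO and the ring B phenol benzyl 2,4-dihydroxy-3,6-dimethylbenzoate A2 would be joined with Pd(OAc)2 and a wide-bite-angle diphosphine, reduced in the flask to zerovalent palladium. Oxidative addition into the C1–I bond of A1, CO insertion and capture of the aroyl complex of divalent palladium by the 4'-phenoxide of A2 would give the key-step product benzyl 4-[(3-formyl-2,4-dimethoxy-6-methylbenzoyl)oxy]-2-hydroxy-3,6-dimethylbenzoate A3.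
- In its favour: it is convergent, no acid derivative of ring A has to be made, the aldehyde of A1 serves as an unprotected precursor of the CH2OH group, and each elementary step belongs to a well-established reaction class.
- Against it here: the iodine of A1 is flanked by two ortho substituents, so oxidative addition and the final C–O bond formation with a weakly nucleophilic, ortho-methylated phenol are expected to be slow. A2 offers two hydroxyl groups to the aroyl palladium. The end game from A3 must reduce the aldehyde and hydrogenolyse the benzyl ester while the activated benzylic oxygen is unprotected.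
- Comparison: on step count (about seven operations against eleven) and on precedent this alternative is the better plan. It equals the chosen plan in avoiding acyl substitution at the hindered acid. The chosen plan is better in that O2' and O4' never compete and the benzylic oxygen is protected during hydrogenolysis, which A3 does not allow.

Alternative 2: Ring B is cut at C3'–C4' and C1'–C6', and the depside ester is left for a later, separate step. In the forward direction the bis(silyl enol ether) (1Z,3Z)-1-(benzyloxy)-1,3-bis[(trimethylsilyl)oxy]penta-1,3-diene A4 and the vinylogous acid chloride (2E)-3-methoxybut-2-enoyl chloride A5 would combine under TiCl4. The terminal carbon of A4 is acylated, the central carbon then adds to the methoxy-bearing carbon with loss of methanol, and aromatisation gives A2 as the key-step product.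
- In its favour: both partners come from cheap acyclic keto esters, the benzyl ester and both hydroxyl groups are delivered directly, and the (3+3) cyclisation of bis(silyl enol ethers) is a known reaction class, so its precedent is better than that of the chosen key step.
- Against it here: the ring pattern depends on which electrophilic carbon of A5 is attacked first; the opposite order would give a 2,6-dihydroxy-3,4-dimethyl isomer. More seriously, A2 must still be esterified with the hindered acid 7 by acyl substitution, selectively at O4'. Ring B of this pattern is also within a short distance of commercial material, so building it gains little.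
- Comparison: structurally it leaves the central difficulty untouched, whereas the chosen plan removes it. Mechanistically it is the safer ring synthesis. On step economy the two are about equal once the four steps to 7, the esterification and two deprotections are added. Both plans fix the substitution pattern of ring B through the polarity of the two partners, and in that respect they are equal.

Alternative 3: Ring A is cut at C1–C6 and is thought of as a folded polyketide chain. The phenol benzyl 2-(benzyloxy)-4-hydroxy-3,6-dimethylbenzoate A6 would be acylated to the triketo ester benzyl 2-(benzyloxy)-3,6-dimethyl-4-[(3,5,7-trioxooctanoyl)oxy]benzoate A7. Aldol attack of the C2 methylene of A7 on its C7 ketone, dehydration and enolisation would then give the key-step product benzyl 2-(benzyloxy)-4-[(2,4-dihydroxy-6-methylbenzoyl)oxy]-3,6-dimethylbenzoate A8.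
- In its favour: the ester is formed from an unhindered aliphatic acyl group, for example by trapping an acylketene, before ring A exists. This is the same advantage the chosen plan has, and here the two are equal. The aldol aromatisation of triketo esters to 2,4-dihydroxy-6-methylbenzoates is biomimetic and has better precedent than the chosen key step.
- Against it here: an aryl ester of a β-keto acid is a good ketene precursor, so basic cyclisation conditions could expel A6, and Claisen-type closure could compete with the aldol mode. A8 also lacks both O-methyl groups and the C3 hydroxymethyl group. It would need methylation of a chelated phenol, a formylation that must choose C3 over C5, a reduction, and a double hydrogenolysis next to an unprotected activated benzylic alcohol.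
- Comparison: the chosen plan carries every ring A substituent from the first steps, and it is shorter by the four or more steps needed after A8 plus the selective protection needed to reach A6. The alternative is better only in precedent for its ring-forming step.

Key step: step 9

Remark on the chemistry: step 9 needs the E isomer of 15, with the ester trans to the diazoacetyl group. A half ester from the ring opening of citraconic anhydride would be Z, and acylating diazomethane with its acid chloride would compete with dipolar cycloaddition to the doubly activated alkene. Compound 15 is therefore built by Wittig olefination and diazo transfer, which is also one step shorter.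

Remark on numbering: alkoxide, carboxylate and enolate salts formed by simple deprotonation of a numbered compound are treated as that compound and carry no number of their own.

## Route

Step 1
Reactants: 1 3,5-dimethoxytoluene
Product: 3 (2,6-dimethoxy-4-methylphenyl)methanol, via 2,6-dimethoxy-4-methylphenyllithium 2 (not isolated)
Conditions: n-BuLi, THF, 0 °C to rt; (CH2O)n, 0 °C to rt; aq. NH4Cl
Reagents that add atoms: formaldehyde (as paraformaldehyde), C=O
Why: Directed ortho-metalation removes the proton between the two methoxy groups, which is the most acidic and doubly coordinated site, and the aryllithium is hydroxymethylated by formaldehyde.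

Step 2
Reactants: 3 (2,6-dimethoxy-4-methylphenyl)methanol
Product: 4 [(2,6-dimethoxy-4-methylphenyl)methoxy]tri(propan-2-yl)silane
Conditions: TIPSCl, imidazole, DMF, rt
Reagents that add atoms: chlorotri(propan-2-yl)silane, CC(C)[Si](Cl)(C(C)C)C(C)C
Why: Imidazole-promoted silylation of a primary alcohol; the bulky silyl ether should withstand organolithium reagents, mild base and the later ketene chemistry, where a free hydroxyl would be acylated.

Step 3
Reactants: 4 [(2,6-dimethoxy-4-methylphenyl)methoxy]tri(propan-2-yl)silane
Product: 5 [(3-bromo-2,6-dimethoxy-4-methylphenyl)methoxy]tri(propan-2-yl)silane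
Conditions: NBS, MeCN, 0 °C, dark
Reagents that add atoms: N-bromosuccinimide, O=C1CCC(=O)N1Br
Why: Electrophilic aromatic bromination; the two free ring positions are equivalent, each para to one methoxy group and ortho to the other, and the polar, radical-free conditions leave the benzylic positions alone.

Step 4
Reactants: 5 [(3-bromo-2,6-dimethoxy-4-methylphenyl)methoxy]tri(propan-2-yl)silane
Product: 7 2,4-dimethoxy-6-methyl-3-({[tri(propan-2-yl)silyl]oxy}methyl)benzoic acid, via ring A aryllithium 6 (not isolated)
Conditions: n-BuLi, THF, −78 °C; CO2, −78 to 0 °C; cold dilute HCl to pH 4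
Reagents that add atoms: carbon dioxide, O=C=O
Why: Bromine–lithium exchange is faster than any deprotonation at −78 °C and the aryllithium is carboxylated by CO2; brief cold acidification to pH 4 should leave the silyl ether intact.

Step 5
Reactants: 8 trimethyl(prop-1-yn-1-yl)silane
Product: 9 phenyl(prop-1-yn-1-yl)iodonium trifluoromethanesulfonate
Conditions: PhIO (1 equiv), Tf2O (0.5 equiv), CH2Cl2, 0 °C; then 8, 0 °C to rt; precipitation with Et2O
Reagents that add atoms: iodosylbenzene, O=Ic1ccccc1; trifluoromethanesulfonic anhydride, O=S(=O)(OS(=O)(=O)C(F)(F)F)C(F)(F)F
Why: The μ-oxo bis(triflate) of trivalent iodine formed from PhIO and Tf2O attacks the silicon-bearing alkyne carbon and silicon leaves (ipso-substitution), the standard preparation of alkynyl(phenyl)iodonium triflates from alkynylsilanes.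

Step 6
Reactants: 7 2,4-dimethoxy-6-methyl-3-({[tri(propan-2-yl)silyl]oxy}methyl)benzoic acid; 9 phenyl(prop-1-yn-1-yl)iodonium trifluoromethanesulfonate
Product: 10 prop-1-yn-1-yl 2,4-dimethoxy-6-methyl-3-({[tri(propan-2-yl)silyl]oxy}methyl)benzoate
Conditions: NaH, THF, 0 °C; then 9, CH2Cl2, −40 °C to rt; filtration through Et3N-deactivated silica
Reagents that add atoms: none
Why: Alkynyl carboxylate formation through an alkynyl(phenyl)iodonium carboxylate: the carboxylate oxygen adds to the alkyne carbon remote from iodine, iodobenzene departs and a 1,2-shift restores the triple bond; the methyl group offers no C–H bond placed for insertion, and the ortho substituents do not interfere because C7 is never attacked.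

Step 7
Reactants: 11 butane-2,3-dione; 12 benzyl (triphenyl-λ5-phosphanylidene)acetate
Product: 13 benzyl (2E)-3-methyl-4-oxopent-2-enoate
Conditions: 11 (3 equiv), CH2Cl2, 0 °C to rt; chromatography
Reagents that add atoms: none
Why: Wittig olefination of one carbonyl of the 1,2-dione by a stabilised ylide, expected to favour the E alkene with the ester trans to the acetyl group; the excess of dione suppresses double olefination and the minor Z isomer is removed on silica.

Step 8
Reactants: 13 benzyl (2E)-3-methyl-4-oxopent-2-enoate
Product: 15 benzyl (2E)-5-diazo-3-methyl-4-oxopent-2-enoate, via trifluoroacetyl diketone 14 (not isolated)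
Conditions: LiN(SiMe3)2, THF, −78 °C (13 added to the base); CF3CO2CH2CF3, −78 °C; aq. HCl work-up; then MsN3, Et3N, H2O (1 equiv), MeCN, rt
Reagents that add atoms: methanesulfonyl azide, CS(=O)(=O)N=[N+]=[N-]
Why: Detrifluoroacetylative diazo transfer: kinetic enolisation of the methyl ketone, Claisen trifluoroacetylation, then diazo transfer with loss of the trifluoroacetyl group as its sulfonamide; this is the established route to unsaturated diazo ketones, needs no diazomethane and leaves the alkene geometry untouched.

Step 9
Reactants: 10 prop-1-yn-1-yl 2,4-dimethoxy-6-methyl-3-({[tri(propan-2-yl)silyl]oxy}methyl)benzoate; 15 benzyl (2E)-5-diazo-3-methyl-4-oxopent-2-enoate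
Product: 20 benzyl 4-{[2,4-dimethoxy-6-methyl-3-({[tri(propan-2-yl)silyl]oxy}methyl)benzoyl]oxy}-2-hydroxy-3,6-dimethylbenzoate, via vinylketene 16 (not isolated), via cyclobutenone 17 (not isolated), via dienylketene 18 (not isolated), via cyclohexadienone 19 (not isolated)
Conditions: 15 (2 equiv) added over 4 h to 10 (0.3 M), hν (365 nm), degassed ClCH2CH2Cl, rt; then 80 °C
Reagents that add atoms: none
Why: Proposed new method: light at 365 nm should expel N2 from 15 with a Wolff shift of the alkenyl group (C5'–C6') to give vinylketene 16, whose ester stays trans to the ketene and so cannot close onto it. The alkyne of 10 is polarised by its acyloxy oxygen in the sense of an ynamide, so its methyl-bearing carbon should attack the ketene carbon (C2'–C3') and the oxygen-bearing carbon should then close onto the former diazo carbon (C4'–C5'), a stepwise (2+2) addition giving cyclobutenone 17. On heating, 17 should open reversibly by 4π electrocyclic cleavage to dienylketene 18, and the isomer holding C2' and C1' on the same side of C4'=C5' is removed by a thermal disrotatory 6π electrocyclisation (C1'–C2'), the only ring closure of the step, to give cyclohexadienone 19, which enolises to the C2' phenol of 20. The closest known reaction type is the Danheiser benzannulation of unsaturated diazo ketones with ynol ethers, siloxyalkynes and ynamides; an alkynyl carboxylate has not been shown as the alkyne partner. No stereocentre is created in 20: the single sp3 ring carbon of 17 and of 19 is racemic and disappears on ring opening and on enolisation. The step needs oxygen at C4' and methyl at C3'; this rests on the oxygen polarisation of the alkyne, which is weaker than in an ynol ether, so 15 is fed slowly into concentrated 10 to keep 16 in a large excess of alkyne. It also needs 10 and the vinylogous anhydride 17 not to transfer their acyl group; the two ortho substituents flanking the ring A carbonyl and the hydrogen bond tying the new C2' phenol to the benzyl ester should secure this, and light of 365 nm is not absorbed by the aryl ester.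

Step 10
Reactants: 20 benzyl 4-{[2,4-dimethoxy-6-methyl-3-({[tri(propan-2-yl)silyl]oxy}methyl)benzoyl]oxy}-2-hydroxy-3,6-dimethylbenzoate
Product: 21 4-{[2,4-dimethoxy-6-methyl-3-({[tri(propan-2-yl)silyl]oxy}methyl)benzoyl]oxy}-2-hydroxy-3,6-dimethylbenzoic acid
Conditions: H2 (1 atm), Pd/C, EtOAc, rt
Reagents that add atoms: none
Why: Hydrogenolysis of a benzyl ester over palladium on carbon; the aryl ester and methyl ethers are inert, and the bulky benzylic silyl ether should survive in a neutral aprotic solvent, which is why this step precedes desilylation.

Step 11
Reactants: 21 4-{[2,4-dimethoxy-6-methyl-3-({[tri(propan-2-yl)silyl]oxy}methyl)benzoyl]oxy}-2-hydroxy-3,6-dimethylbenzoic acid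
Product: 22 4-{[3-(hydroxymethyl)-2,4-dimethoxy-6-methylbenzoyl]oxy}-2-hydroxy-3,6-dimethylbenzoic acid
Conditions: HF·pyridine, pyridine, THF, 0 °C to rt; pH 7 buffer work-up
Reagents that add atoms: none
Why: Fluoride-driven cleavage of the Si–O bond; the pyridine-buffered reagent is neither basic enough to open the aryl ester nor acidic enough to ionise the benzylic alcohol, and no lactone can form because the CH2OH group is meta to the ester carbonyl.

## Compound list

1 | 3,5-dimethoxytoluene (1,3-dimethoxy-5-methylbenzene) | COc1cc(C)cc(OC)c1 | starting material
2 | (2,6-dimethoxy-4-methylphenyl)lithium | [Li]c1c(OC)cc(C)cc1OC | intermediate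
3 | (2,6-dimethoxy-4-methylphenyl)methanol | COc1cc(C)cc(OC)c1CO | intermediate
4 | [(2,6-dimethoxy-4-methylphenyl)methoxy]tri(propan-2-yl)silane | COc1cc(C)cc(OC)c1CO[Si](C(C)C)(C(C)C)C(C)C | intermediate
5 | [(3-bromo-2,6-dimethoxy-4-methylphenyl)methoxy]tri(propan-2-yl)silane | COc1cc(C)c(Br)c(OC)c1CO[Si](C(C)C)(C(C)C)C(C)C | intermediate
6 | [2,4-dimethoxy-6-methyl-3-({[tri(propan-2-yl)silyl]oxy}methyl)phenyl]lithium | COc1cc(C)c([Li])c(OC)c1CO[Si](C(C)C)(C(C)C)C(C)C | intermediate
7 | 2,4-dimethoxy-6-methyl-3-({[tri(propan-2-yl)silyl]oxy}methyl)benzoic acid | COc1cc(C)c(C(=O)O)c(OC)c1CO[Si](C(C)C)(C(C)C)C(C)C | intermediate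
8 | trimethyl(prop-1-yn-1-yl)silane, 1-(trimethylsilyl)propyne | CC#C[Si](C)(C)C | starting material
9 | phenyl(prop-1-yn-1-yl)iodonium trifluoromethanesulfonate | CC#C[I+]c1ccccc1.[O-]S(=O)(=O)C(F)(F)F | intermediate
10 | prop-1-yn-1-yl 2,4-dimethoxy-6-methyl-3-({[tri(propan-2-yl)silyl]oxy}methyl)benzoate | CC#COC(=O)c1c(C)cc(OC)c(CO[Si](C(C)C)(C(C)C)C(C)C)c1OC | intermediate
11 | butane-2,3-dione | CC(=O)C(C)=O | starting material
12 | benzyl (triphenyl-λ5-phosphanylidene)acetate | O=C(C=P(c1ccccc1)(c1ccccc1)c1ccccc1)OCc1ccccc1 | starting material
13 | benzyl (2E)-3-methyl-4-oxopent-2-enoate | CC(=O)/C(C)=C/C(=O)OCc1ccccc1 | intermediate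
14 | benzyl (2E)-7,7,7-trifluoro-3-methyl-4,6-dioxohept-2-enoate | O=C(OCc1ccccc1)/C=C(C)/C(=O)CC(=O)C(F)(F)F | intermediate
15 | benzyl (2E)-5-diazo-3-methyl-4-oxopent-2-enoate | O=C(OCc1ccccc1)/C=C(C)/C(=O)C=[N+]=[N-] | intermediate
16 | benzyl (2E)-3-methyl-5-oxopenta-2,4-dienoate | O=C=C/C(C)=C/C(=O)OCc1ccccc1 | intermediate
17 | benzyl (2E)-3-(2-{[2,4-dimethoxy-6-methyl-3-({[tri(propan-2-yl)silyl]oxy}methyl)benzoyl]oxy}-3-methyl-4-oxocyclobut-2-en-1-yl)but-2-enoate, racemic | CC1=C(OC(=O)c2c(C)cc(OC)c(CO[Si](C(C)C)(C(C)C)C(C)C)c2OC)C(/C(C)=C/C(=O)OCc2ccccc2)C1=O | intermediate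
18 | benzyl (2E,4E)-5-{[2,4-dimethoxy-6-methyl-3-({[tri(propan-2-yl)silyl]oxy}methyl)benzoyl]oxy}-3,6-dimethyl-7-oxohepta-2,4,6-trienoate | O=C=C(C)/C(OC(=O)c1c(C)cc(OC)c(CO[Si](C(C)C)(C(C)C)C(C)C)c1OC)=C\C(C)=C\C(=O)OCc1ccccc1 | intermediate
19 | benzyl 4-{[2,4-dimethoxy-6-methyl-3-({[tri(propan-2-yl)silyl]oxy}methyl)benzoyl]oxy}-2,5-dimethyl-6-oxocyclohexa-2,4-diene-1-carboxylate, racemic | CC1=CC(OC(=O)c2c(C)cc(OC)c(CO[Si](C(C)C)(C(C)C)C(C)C)c2OC)=C(C)C(=O)C1C(=O)OCc1ccccc1 | intermediate
20 | benzyl 4-{[2,4-dimethoxy-6-methyl-3-({[tri(propan-2-yl)silyl]oxy}methyl)benzoyl]oxy}-2-hydroxy-3,6-dimethylbenzoate | COc1cc(C)c(C(=O)Oc2cc(C)c(C(=O)OCc3ccccc3)c(O)c2C)c(OC)c1CO[Si](C(C)C)(C(C)C)C(C)C | intermediate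
21 | 4-{[2,4-dimethoxy-6-methyl-3-({[tri(propan-2-yl)silyl]oxy}methyl)benzoyl]oxy}-2-hydroxy-3,6-dimethylbenzoic acid | COc1cc(C)c(C(=O)Oc2cc(C)c(C(=O)O)c(O)c2C)c(OC)c1CO[Si](C(C)C)(C(C)C)C(C)C | intermediate
22 | 4-{[3-(hydroxymethyl)-2,4-dimethoxy-6-methylbenzoyl]oxy}-2-hydroxy-3,6-dimethylbenzoic acid | COc1cc(C)c(C(=O)Oc2cc(C)c(C(=O)O)c(O)c2C)c(OC)c1CO | target

## Step count and risk

Total step count: 11. Longest linear sequence: 8 steps (steps 1, 2, 3, 4, 6, 9, 10, 11, from 1 to 22).

Least certain steps:

Step 9 (key step, proposed new method). The likeliest failure is a (2+2) addition of 16 to the weakly polarised alkyne of 10 that is too slow, so that the ketene dimerises or is lost to adventitious nucleophiles. The other risk is acyl migration within the zwitterionic adduct before the four-membered ring closes. The fallback uses known chemistry and sets out from 15 and 7. Compound 15 would be photolysed and heated with a proven class of partner, tri(propan-2-yl)(prop-1-yn-1-yloxy)silane F1, obtained by O-silylation of lithium propynolate, to give benzyl 2-hydroxy-3,6-dimethyl-4-{[tri(propan-2-yl)silyl]oxy}benzoate F2. Bu4NF would free the 4'-phenol to give benzyl 2,4-dihydroxy-3,6-dimethylbenzoate F3. Acid 7 would be converted under neutral conditions with 1-chloro-N,N,2-trimethylprop-1-en-1-amine into 2,4-dimethoxy-6-methyl-3-({[tri(propan-2-yl)silyl]oxy}methyl)benzoyl chloride F4. The monosodium salt of F3 (NaH, 1 equiv, THF), in which the non-chelated and more acidic 4'-hydroxyl is deprotonated, would be acylated by F4. This returns to the route at 20, at the price of the hindered acyl substitution that the key step was meant to avoid.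

Step 6. The alkylidene carbene on the way to 10 may be diverted by solvent or by the carbonyl oxygen, and the alkynyl ester may be hydrated on acidic supports during isolation. The fallback sets out from 7 and 8 and avoids the isolated iodonium salt. Two equivalents of 7 would undergo ligand exchange with PhI(OAc)2, with acetic acid removed under vacuum, to give phenyl-λ3-iodanediyl bis[2,4-dimethoxy-6-methyl-3-({[tri(propan-2-yl)silyl]oxy}methyl)benzoate] F5. Compound 8 would be cleaved with MeLi to prop-1-yn-1-yllithium F6, which is added to F5 at −78 °C. The alkynyl ester then forms with loss of iodobenzene and one equivalent of 7 is recovered as its salt. The route is rejoined at 10.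

Step 8. Enolate chemistry is run on a substrate with a doubly activated alkene: conjugate addition of the enolate or the amide base to unreacted 13, or deprotonation at the C3 methyl instead of the acetyl methyl, may erode the yield. The fallback sets out from 12. Wittig reaction with tert-butyl 2-oxopropanoate would give 4-benzyl 1-tert-butyl (2E)-2-methylbut-2-enedioate F7, and CF3CO2H would cleave the tert-butyl ester to (2E)-4-(benzyloxy)-2-methyl-4-oxobut-2-enoic acid F8. Oxalyl chloride with catalytic DMF would give benzyl (2E)-4-chloro-3-methyl-4-oxobut-2-enoate F9, which is acylated onto (trimethylsilyl)diazomethane in MeCN at 0 °C. The route is rejoined at 15. The bulky silyl diazomethane and the trisubstituted alkene should limit the competing dipolar cycloaddition, which is why this longer path is only the reserve.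

Step 1. Capture of the aryllithium by slowly depolymerising paraformaldehyde may be incomplete, and the alkoxide formed may add further formaldehyde. The fallback sets out from 1: the same lithiation would be quenched with DMF to give 2,6-dimethoxy-4-methylbenzaldehyde F10, which is reduced with NaBH4 in MeOH. The route is rejoined at 3 at the cost of one extra step.

## Further compounds

F1 | step 9 | tri(propan-2-yl)(prop-1-yn-1-yloxy)silane | CC#CO[Si](C(C)C)(C(C)C)C(C)C
F2 | step 9 | benzyl 2-hydroxy-3,6-dimethyl-4-{[tri(propan-2-yl)silyl]oxy}benzoate | Cc1cc(O[Si](C(C)C)(C(C)C)C(C)C)c(C)c(O)c1C(=O)OCc1ccccc1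
F3 | step 9 | benzyl 2,4-dihydroxy-3,6-dimethylbenzoate | Cc1cc(O)c(C)c(O)c1C(=O)OCc1ccccc1
F4 | step 9 | 2,4-dimethoxy-6-methyl-3-({[tri(propan-2-yl)silyl]oxy}methyl)benzoyl chloride | COc1cc(C)c(C(=O)Cl)c(OC)c1CO[Si](C(C)C)(C(C)C)C(C)C
F5 | step 6 | phenyl-λ3-iodanediyl bis[2,4-dimethoxy-6-methyl-3-({[tri(propan-2-yl)silyl]oxy}methyl)benzoate] | O=C(O[I](OC(=O)c1c(C)cc(OC)c(CO[Si](C(C)C)(C(C)C)C(C)C)c1OC)c1ccccc1)c1c(C)cc(OC)c(CO[Si](C(C)C)(C(C)C)C(C)C)c1OC
F6 | step 6 | prop-1-yn-1-yllithium | [Li]C#CC
F7 | step 8 | 4-benzyl 1-tert-butyl (2E)-2-methylbut-2-enedioate | CC(C)(C)OC(=O)/C(C)=C/C(=O)OCc1ccccc1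
F8 | step 8 | (2E)-4-(benzyloxy)-2-methyl-4-oxobut-2-enoic acid | OC(=O)/C(C)=C/C(=O)OCc1ccccc1
F9 | step 8 | benzyl (2E)-4-chloro-3-methyl-4-oxobut-2-enoate | ClC(=O)/C(C)=C/C(=O)OCc1ccccc1
F10 | step 1 | 2,6-dimethoxy-4-methylbenzaldehyde | COc1cc(C)cc(OC)c1C=O
A1 | alternative 1 | 3-iodo-2,6-dimethoxy-4-methylbenzaldehyde | COc1cc(C)c(I)c(OC)c1C=O
A2 | alternative 1 | benzyl 2,4-dihydroxy-3,6-dimethylbenzoate (also the key-step product of alternative 2) | Cc1cc(O)c(C)c(O)c1C(=O)OCc1ccccc1
A3 | alternative 1 | benzyl 4-[(3-formyl-2,4-dimethoxy-6-methylbenzoyl)oxy]-2-hydroxy-3,6-dimethylbenzoate | COc1cc(C)c(C(=O)Oc2cc(C)c(C(=O)OCc3ccccc3)c(O)c2C)c(OC)c1C=O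
A4 | alternative 2 | (1Z,3Z)-1-(benzyloxy)-1,3-bis[(trimethylsilyl)oxy]penta-1,3-diene | C/C=C(/C=C(/OCc1ccccc1)O[Si](C)(C)C)O[Si](C)(C)C
A5 | alternative 2 | (2E)-3-methoxybut-2-enoyl chloride | CO/C(C)=C/C(Cl)=O
A6 | alternative 3 | benzyl 2-(benzyloxy)-4-hydroxy-3,6-dimethylbenzoate | Cc1cc(O)c(C)c(OCc2ccccc2)c1C(=O)OCc1ccccc1
A7 | alternative 3 | benzyl 2-(benzyloxy)-3,6-dimethyl-4-[(3,5,7-trioxooctanoyl)oxy]benzoate | CC(=O)CC(=O)CC(=O)CC(=O)Oc1cc(C)c(C(=O)OCc2ccccc2)c(OCc2ccccc2)c1C
A8 | alternative 3 | benzyl 2-(benzyloxy)-4-[(2,4-dihydroxy-6-methylbenzoyl)oxy]-3,6-dimethylbenzoate | Cc1cc(O)cc(O)c1C(=O)Oc1cc(C)c(C(=O)OCc2ccccc2)c(OCc2ccccc2)c1C
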